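**The pitfall.** Following target by itself misleads in the spring run. In the spring run it read 42% at 15.0 min and 41% at 30.0 min, which looks like a plateau, but over-reaction product climbed from 10% to 32% over the same time. So I read the runs another way, to decide which new recipe to keep for making target.

| flask | starting material | solid reagent | free catalyst | second catalyst | temperature | remark | time |
|---|---|---|---|---|---|---|---|
| spring | 0.80 M | 1.2 M | 40 mM | 16 mM | 20 °C | run made earlier |  |
| dusk | 0.80 M | 1.9 M | 40 mM | 16 mM | 45 °C | run made earlier |  |
| winter | 0.80 M | 0.88 M | 20 mM | 16 mM | 20 °C | run made earlier |  |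
| gamma | 0.80 M | 0.880 M | 40 mM | 16 mM | 25 °C |  | 30 min |
| zeta | 0.80 M | 0.880 M | 40 mM | 16 mM | 45 °C |  | 30 min |
| theta | 0.80 M | 0.880 M | 40 mM | 16 mM | 65 °C |  | 30 min |

| run | time / min | starting material / % | uncatalysed product / % | target / % | over-reaction product / % |
|---|---|---|---|---|---|
| spring | 2.50 | 49 | 3 | 12 | 2 |
| spring | 5.00 | 42 | 6 | 16 | 0 |
| spring | 8.00 | 32 | 11 | 29 | 2 |
| spring | 15.0 | 19 | 17 | 42 | 10 |
| spring | 30.0 | 2 | 18 | 41 | 32 |
| dusk | 1.00 | 81 | 3 | 2 | 2 |
| dusk | 2.00 | 72 | 11 | 6 | 0 |
| dusk | 3.00 | 62 | 22 | 4 | 0 |
| dusk | 6.00 | 34 | 44 | 14 | 5 |
| dusk | 12.0 | 8 | 66 | 12 | 18 |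
| winter | 6.00 | 38 | 7 | 23 | 1 |
| winter | 12.0 | 22 | 15 | 41 | 3 |
| winter | 20.0 | 14 | 19 | 50 | 8 |
| winter | 25.0 | 10 | 19 | 52 | 9 |
| winter | 30.0 | 10 | 18 | 50 | 10 |

(standard deviation of a reading: 1.5 percentage points)

* which of these there is most of at the end, counted by the starting material in it, gamma (uncatalysed product / starting material / over-reaction product / target)
* which of these there is most of at the end, counted by the starting material in it, zeta (uncatalysed product / starting material / over-reaction product / target)
* which of these there is most of at the end, counted by the starting material in it, theta (uncatalysed product / starting material / over-reaction product / target)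
* final amount of the leader among these, as a percentage of the starting material charged, in gamma
* final amount of the leader among these, as a percentage of the starting material charged, in zeta
* final amount of the leader among these, as a percentage of the starting material charged, in theta

- solid reagent is a solid; its amount is given per volume of the solution
- the earlier runs were read with a standard deviation of 1.5 percentage points
- at the start none of the solid reagent is in solution

**The split.** I used the split s, a selectivity factor: uncatalysed product divided by target plus over-reaction product, at the last reading. It read 0.300 in the winter run at 20 °C, last read at 30.0 min, and 2.20 in the dusk run at 45 °C, last read at 12.0 min, though the dusk run held more solid reagent and twice the free catalyst. The split energy E, the slope of the logarithm of s against minus the inverse of RT (T absolute temperature, R the gas constant), came to 61.8 kJ mol⁻¹. That figure is a reading, and booking the difference between these two runs to temperature was my assumption.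

**My reckoning.** E gave s of 0.459 for gamma and 8.76 for theta, while zeta shares the temperature of dusk. Above 1, uncatalysed product outweighs target and over-reaction product together, so I expected it to lead in zeta and theta. On the dusk product sum of 96.0%, I reckoned 66.0% for zeta and 86.2% for theta.

Target's share of its own branch read 0.562 in spring and 0.833 in winter, both above the gamma split, so I expected target to lead in gamma. On the winter product sum of 78.0%, those shares give 30.0% and 44.6%. Gamma has the catalyst of spring and the reagent of winter, so I took the mean, 37.3%. I kept gamma and dropped zeta and theta.

**The forecast.** The forecast gave target 48% in gamma, above my figure, and uncatalysed product 70% in zeta and 85% in theta, holding that “the uncatalysed path has the higher effective temperature dependence, or the catalyst fails when hot”.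

**The result.** Target led gamma at 37.0%; uncatalysed product led zeta at 65.7% and theta at 91.8%.

    starting material + free catalyst ⇌ free catalyst + intermediate (K = 0.680, k = 0.440 M⁻¹ s⁻¹, Ea = 38.0 kJ mol⁻¹, ΔH = −56.0 kJ mol⁻¹)
    coupling partner + second catalyst + intermediate → second catalyst + target (k = 0.540 M⁻² s⁻¹, Ea = 45.0 kJ mol⁻¹)
    coupling partner + free catalyst + target → free catalyst + over-reaction product (k = 0.0500 M⁻² s⁻¹, Ea = 58.0 kJ mol⁻¹)
    starting material + coupling partner → uncatalysed product (k = 0.00250 M⁻¹ s⁻¹, Ea = 59.0 kJ mol⁻¹)
    solid reagent ⇌ coupling partner, rate k5*(cs5 - [coupling partner]) while solid is left; crystals form when [coupling partner] > cs5 (solubility = 0.500 M, k = 0.00670 s⁻¹)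
    (constants at 25 °C)

**The check.** In gamma, target stood at 36.6% at 15.0 min and 37.0% at 30.0 min, while over-reaction product rose from 12.5% to 20.1%. The gamma split came to 0.448 against my 0.459, but the theta split came to 12.0 against my 8.76. Put to a neighbour of theta at 90 °C, E gives s of 39.8, so 97.5% of the products should be uncatalysed; that flask ended with 98.5% uncatalysed product beside 1.48% over-reaction product.

(The data were generated by integration for substances that don't exist, and the scatter is random.)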